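**Retrosynthetic overview**
1. Target ⇐ desilylation and hydrogenolysis of a fully protected biflavan (benzyl on the six phenols, TBS on the 3',4'-diol). Unprimed locants and rings A (benzo), B (aryl), C (pyran) are the upper unit; primed locants and rings D (benzo), E (aryl), F (pyran) are the lower unit.
2. Ring C is closed last by an invertive intramolecular Mitsunobu etherification that forms O1–C2 from an (R)-carbinol, so the 2,4-trans relationship is set by the reagent, not by the substrate. The feature that allows it: the phenolic O1 on C8a of ring A lies five atoms from the benzylic, ring-B-bearing C2 across the unsubstituted C3 methylene, so a 6-exo-tet SN2 closure is open.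
3. C2 carbinol ⇐ CBS reduction of the aryl ketone. C4–C6' bond and the C4 stereocentre ⇐ [RhCl(C2H4)2]2/chiral-diene 1,4-addition of the lower-unit C6' boronic acid to a ring-A/ring-B enone from a Claisen–Schmidt condensation.
4. Lower unit ⇐ all-cis 3',4'-diol from a 2,3-trans-dihydroflavonol by Mitsunobu inversion at C3' and carbonyl reduction; dihydroflavonol ⇐ Juliá–Colonna epoxide of a 2'-O-MOM chalcone by acid-triggered 6-endo closure of ring F; the C6' bromine is placed on gallacetophenone at the outset.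
5. Ring order: ring F first (step 6), ring C last (step 17); rings A, B, D and E come from purchased arenes.

Key step: step 17

Assumption: the sense of induction in steps 5, 14 and 15 is taken from the usual empirical models; if a first run shows the opposite sense, the antipodal catalyst (poly-D-leucine, the enantiomeric diene, (R)-CBS) is the one meant.

**Route**

Step 1
Reactants: 1 1-(2,3,4-trihydroxyphenyl)ethanone (gallacetophenone)
Product: 2 1-[3,4-bis(benzyloxy)-2-hydroxyphenyl]ethanone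
Conditions: BnBr (2.1 equiv), K2CO3, DMF, rt
Reagents that add atoms: benzyl bromide, BrCc1ccccc1
Why: Williamson etherification in which the 2-OH, held in a hydrogen bond to the acetyl carbonyl, is the least nucleophilic oxygen, so two equivalents of halide should alkylate O3 and O4 only.

Step 2
Reactants: 2 1-[3,4-bis(benzyloxy)-2-hydroxyphenyl]ethanone
Product: 3 1-[3,4-bis(benzyloxy)-5-bromo-2-hydroxyphenyl]ethanone
Conditions: NBS, MeCN, 0 °C
Reagents that add atoms: N-bromosuccinimide, O=C1CCC(=O)N1Br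
Why: Electrophilic aromatic bromination directed para to the free phenol and ortho to the 4-benzyloxy group, the only other open position being ortho to the acyl group and deactivated, so bromine goes to the carbon that becomes C6'.

Step 3
Reactants: 3 1-[3,4-bis(benzyloxy)-5-bromo-2-hydroxyphenyl]ethanone
Product: 4 1-[3,4-bis(benzyloxy)-5-bromo-2-(methoxymethoxy)phenyl]ethanone
Conditions: MOMCl, iPr2NEt, CH2Cl2, 0 °C to reflux
Reagents that add atoms: chloromethyl methyl ether, COCCl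
Why: O-alkylation of the phenol as its MOM acetal, which keeps the phenoxide from triggering an Algar–Flynn–Oyamada-type oxidative cyclisation during the basic epoxidation.

Step 4
Reactants: 4 1-[3,4-bis(benzyloxy)-5-bromo-2-(methoxymethoxy)phenyl]ethanone; 5 4-(benzyloxy)benzaldehyde
Product: 6 (E)-1-[3,4-bis(benzyloxy)-5-bromo-2-(methoxymethoxy)phenyl]-3-[4-(benzyloxy)phenyl]prop-2-en-1-one
Conditions: KOH, EtOH/THF, rt
Reagents that add atoms: none
Why: Claisen–Schmidt condensation, the aldol dehydrating to the conjugated E-enone.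

Step 5
Reactants: 6 (E)-1-[3,4-bis(benzyloxy)-5-bromo-2-(methoxymethoxy)phenyl]-3-[4-(benzyloxy)phenyl]prop-2-en-1-one
Product: 7 [3,4-bis(benzyloxy)-5-bromo-2-(methoxymethoxy)phenyl]{(2R,3S)-3-[4-(benzyloxy)phenyl]oxiran-2-yl}methanone
Conditions: poly-L-leucine, urea–H2O2, DBU, THF, rt
Reagents that add atoms: urea–hydrogen peroxide, NC(N)=O.OO
Why: Juliá–Colonna asymmetric nucleophilic epoxidation in which the helical polypeptide selects the enone face for hydroperoxide addition, poly-L-leucine being expected to give the (2R,3S)-trans-epoxide whose two centres become C3' (directly) and C2' (after inversion).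

Step 6
Reactants: 7 [3,4-bis(benzyloxy)-5-bromo-2-(methoxymethoxy)phenyl]{(2R,3S)-3-[4-(benzyloxy)phenyl]oxiran-2-yl}methanone
Product: 9 (2R,3R)-7,8-bis(benzyloxy)-2-[4-(benzyloxy)phenyl]-6-bromo-3-hydroxychroman-4-one, via 2'-hydroxy epoxy ketone 8 (not isolated)
Conditions: HCl (conc. aq.), MeOH/THF, 50 °C
Reagents that add atoms: none
Why: Acid removes the MOM group and the freed phenol opens the epoxide at the benzylic carbon activated by the 4-benzyloxyphenyl group (6-endo, inversion at C2', retention at C3'), the known deprotective cyclisation of chalcone epoxides that closes ring F as the 2,3-trans-dihydroflavonol.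

Step 7
Reactants: 9 (2R,3R)-7,8-bis(benzyloxy)-2-[4-(benzyloxy)phenyl]-6-bromo-3-hydroxychroman-4-one
Product: 10 (2R,3S)-7,8-bis(benzyloxy)-2-[4-(benzyloxy)phenyl]-6-bromo-4-oxochroman-3-yl 4-nitrobenzoate
Conditions: 4-O2NC6H4CO2H, PPh3, DIAD, THF, 0 °C to rt
Reagents that add atoms: 4-nitrobenzoic acid, O=C(O)c1ccc([N+](=O)[O-])cc1
Why: Mitsunobu esterification with inversion at C3', turning the 2,3-trans into the 2,3-cis series; the α-keto carbinol is a good SN2 centre and the equatorial C3'–O bond has no antiperiplanar hydrogen for elimination.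

Step 8
Reactants: 10 (2R,3S)-7,8-bis(benzyloxy)-2-[4-(benzyloxy)phenyl]-6-bromo-4-oxochroman-3-yl 4-nitrobenzoate
Product: 12 (2R,3R,4R)-7,8-bis(benzyloxy)-2-[4-(benzyloxy)phenyl]-6-bromochroman-3,4-diol, via all-cis 4-hydroxy 3-nitrobenzoate 11 (not isolated)
Conditions: NaBH4, THF/MeOH, −20 °C; then K2CO3, MeOH, rt
Reagents that add atoms: none
Why: Hydride should add to the C4' carbonyl from the face opposite the axial 3'-acyloxy group and the 2'-aryl group, giving the 3,4-cis alcohol, and in situ methanolysis removes the ester to leave the 2,3-cis-3,4-cis diol.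

Step 9
Reactants: 12 (2R,3R,4R)-7,8-bis(benzyloxy)-2-[4-(benzyloxy)phenyl]-6-bromochroman-3,4-diol
Product: 13 (2R,3S,4R)-7,8-bis(benzyloxy)-2-[4-(benzyloxy)phenyl]-6-bromo-3,4-bis[(tert-butyldimethylsilyl)oxy]chromane (spatial arrangement of 12; the C3 descriptor changes by priority only)
Conditions: TBSOTf, 2,6-lutidine, CH2Cl2, 0 °C
Reagents that add atoms: tert-butyldimethylsilyl trifluoromethanesulfonate, CC(C)(C)[Si](C)(C)OS(=O)(=O)C(F)(F)F
Why: Silylation of both secondary alcohols under basic, non-ionising conditions, which protects the ionisation-prone benzylic C4' oxygen function with groups that later come off with fluoride instead of acid.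

Step 10
Reactants: 13 (2R,3S,4R)-7,8-bis(benzyloxy)-2-[4-(benzyloxy)phenyl]-6-bromo-3,4-bis[(tert-butyldimethylsilyl)oxy]chromane
Product: 14 {(2R,3S,4R)-7,8-bis(benzyloxy)-2-[4-(benzyloxy)phenyl]-3,4-bis[(tert-butyldimethylsilyl)oxy]chroman-6-yl}boronic acid
Conditions: n-BuLi added to 13 and B(OiPr)3, THF/toluene, −78 °C; then H2O/AcOH
Reagents that add atoms: triisopropyl borate, CC(C)OB(OC(C)C)OC(C)C; water, O
Why: Bromine–lithium exchange with in situ borate trapping, faster than deprotonation of the benzylic ethers, followed by hydrolysis to the arylboronic acid.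

Step 11
Reactants: 15 2,3,4-trihydroxybenzaldehyde
Product: 16 3,4-bis(benzyloxy)-2-hydroxybenzaldehyde
Conditions: BnBr (2.1 equiv), K2CO3, DMF, rt
Reagents that add atoms: benzyl bromide, BrCc1ccccc1
Why: Williamson etherification with the same chelation-based selectivity as in step 1, the formyl-bonded 2-OH staying free.

Step 12
Reactants: 16 3,4-bis(benzyloxy)-2-hydroxybenzaldehyde; 17 1-[4-(benzyloxy)phenyl]ethanone
Product: 18 (E)-3-[3,4-bis(benzyloxy)-2-hydroxyphenyl]-1-[4-(benzyloxy)phenyl]prop-2-en-1-one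
Conditions: KOH (aq.), EtOH, rt
Reagents that add atoms: none
Why: Claisen–Schmidt condensation of a salicylaldehyde with an acetophenone, giving the E-enone that already holds C2, C3, C4 and rings A and B.

Step 13
Reactants: 18 (E)-3-[3,4-bis(benzyloxy)-2-hydroxyphenyl]-1-[4-(benzyloxy)phenyl]prop-2-en-1-one
Product: 19 (E)-3-{3,4-bis(benzyloxy)-2-[(tert-butyldimethylsilyl)oxy]phenyl}-1-[4-(benzyloxy)phenyl]prop-2-en-1-one
Conditions: TBSCl, imidazole, DMF, rt
Reagents that add atoms: tert-butyldimethylsilyl chloride, CC(C)(C)[Si](C)(C)Cl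
Why: Silylation of the phenol, so that no phenoxide deactivates the enone in step 14 and no free phenol takes part in the borane reduction of step 15.

Step 14
Reactants: 19 (E)-3-{3,4-bis(benzyloxy)-2-[(tert-butyldimethylsilyl)oxy]phenyl}-1-[4-(benzyloxy)phenyl]prop-2-en-1-one; 14 {(2R,3S,4R)-7,8-bis(benzyloxy)-2-[4-(benzyloxy)phenyl]-3,4-bis[(tert-butyldimethylsilyl)oxy]chroman-6-yl}boronic acid
Product: 20 (3S)-1-[4-(benzyloxy)phenyl]-3-{3,4-bis(benzyloxy)-2-[(tert-butyldimethylsilyl)oxy]phenyl}-3-{(2R,3S,4R)-7,8-bis(benzyloxy)-2-[4-(benzyloxy)phenyl]-3,4-bis[(tert-butyldimethylsilyl)oxy]chroman-6-yl}propan-1-one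
Conditions: [RhCl(C2H4)2]2 (3 mol %), (R,R)-2,5-diphenylbicyclo[2.2.2]octa-2,5-diene (or its antipode, see assumption), KOH (0.1 equiv), dioxane/H2O 10:1, 30 °C, 19 in excess
Reagents that add atoms: none
Why: Hayashi–Miyaura asymmetric 1,4-addition in which the aryl group passes from boron to monovalent rhodium, the aryl–rhodium species inserts the enone on the face left open by the chiral diene and water protonates the rhodium enolate, so the catalyst sets the diarylmethine centre (the future C4) while the stereocentres of 14 lie too far from C6' to compete.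

Step 15
Reactants: 20 (3S)-1-[4-(benzyloxy)phenyl]-3-{3,4-bis(benzyloxy)-2-[(tert-butyldimethylsilyl)oxy]phenyl}-3-{(2R,3S,4R)-7,8-bis(benzyloxy)-2-[4-(benzyloxy)phenyl]-3,4-bis[(tert-butyldimethylsilyl)oxy]chroman-6-yl}propan-1-one
Product: 21 (1R,3S)-1-[4-(benzyloxy)phenyl]-3-{3,4-bis(benzyloxy)-2-[(tert-butyldimethylsilyl)oxy]phenyl}-3-{(2R,3S,4R)-7,8-bis(benzyloxy)-2-[4-(benzyloxy)phenyl]-3,4-bis[(tert-butyldimethylsilyl)oxy]chroman-6-yl}propan-1-ol
Conditions: (S)-2-methyl-CBS-oxazaborolidine (15 mol %), BH3·SMe2, THF, −20 °C; MeOH quench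
Reagents that add atoms: none
Why: Corey–Bakshi–Shibata reduction of an aryl alkyl ketone, in which the aryl group acts as the large substituent and the (S)-catalyst is expected to deliver the (R)-carbinol under reagent control, the methine centre two atoms away exerting little influence.

Step 16
Reactants: 21 (1R,3S)-1-[4-(benzyloxy)phenyl]-3-{3,4-bis(benzyloxy)-2-[(tert-butyldimethylsilyl)oxy]phenyl}-3-{(2R,3S,4R)-7,8-bis(benzyloxy)-2-[4-(benzyloxy)phenyl]-3,4-bis[(tert-butyldimethylsilyl)oxy]chroman-6-yl}propan-1-ol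
Product: 22 (1R,3R)-1-[4-(benzyloxy)phenyl]-3-[3,4-bis(benzyloxy)-2-hydroxyphenyl]-3-{(2R,3S,4R)-7,8-bis(benzyloxy)-2-[4-(benzyloxy)phenyl]-3,4-bis[(tert-butyldimethylsilyl)oxy]chroman-6-yl}propan-1-ol (spatial arrangement of 21; the C3 descriptor changes by priority only)
Conditions: KHF2, MeOH, rt
Reagents that add atoms: none
Why: Selective cleavage of the phenolic silyl ether, phenoxide being the better leaving group on silicon, while the two secondary alkyl TBS ethers should stay.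

Step 17
Reactants: 22 (1R,3R)-1-[4-(benzyloxy)phenyl]-3-[3,4-bis(benzyloxy)-2-hydroxyphenyl]-3-{(2R,3S,4R)-7,8-bis(benzyloxy)-2-[4-(benzyloxy)phenyl]-3,4-bis[(tert-butyldimethylsilyl)oxy]chroman-6-yl}propan-1-ol
Product: 23 (2R,3S,4R)-7,8-bis(benzyloxy)-2-[4-(benzyloxy)phenyl]-6-{(2S,4R)-7,8-bis(benzyloxy)-2-[4-(benzyloxy)phenyl]chroman-4-yl}-3,4-bis[(tert-butyldimethylsilyl)oxy]chromane (upper unit 2,4-trans; spatial arrangement of the target)
Conditions: PPh3, DIAD (slow addition), toluene, −20 to 0 °C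
Reagents that add atoms: none
Why: The phosphine–azodicarboxylate betaine is protonated by the ring A phenol (O1–H) and turns the C2 carbinol into an alkoxyphosphonium ion, which the phenoxide displaces intramolecularly in an SN2 process, closing ring C through the O1–C2 bond. The closest known reaction type is the intramolecular Mitsunobu etherification of 1-aryl-3-(2-hydroxyaryl)propan-1-ols to 2-arylchromans (flavans). Ring C closes in the 6-exo-tet mode, the leaving oxygen lying outside the forming ring. The new stereocentre C2 is controlled by the carbinol configuration from step 15 and forms with inversion, so it does not depend on the C4 substituent, and the 2,4-trans relationship, which closures through a planar C2 cation or hydrogen delivery to C2 would not favour, follows by design. The step needs SN2 displacement to outrun ionisation of the 4-benzyloxybenzylic oxyphosphonium ion and elimination to the styrene; the unsubstituted C3 methylene, the five-atom distance of the phenoxide, the non-polar solvent and the low temperature should secure this. Chemoselectivity is built in, since the phenol and the carbinol are the only free hydroxyl groups of 22.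

Step 18
Reactants: 23 (2R,3S,4R)-7,8-bis(benzyloxy)-2-[4-(benzyloxy)phenyl]-6-{(2S,4R)-7,8-bis(benzyloxy)-2-[4-(benzyloxy)phenyl]chroman-4-yl}-3,4-bis[(tert-butyldimethylsilyl)oxy]chromane
Product: 24 (2R,3R,4R)-7,8-bis(benzyloxy)-2-[4-(benzyloxy)phenyl]-6-{(2S,4R)-7,8-bis(benzyloxy)-2-[4-(benzyloxy)phenyl]chroman-4-yl}chroman-3,4-diol
Conditions: TBAF, AcOH, THF, 0 °C to rt
Reagents that add atoms: none
Why: Fluoride cleavage of the two alkyl silyl ethers under buffered, non-acidic conditions, so the benzylic C4'–O bond cannot ionise and epimerise.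

Step 19
Reactants: 24 (2R,3R,4R)-7,8-bis(benzyloxy)-2-[4-(benzyloxy)phenyl]-6-{(2S,4R)-7,8-bis(benzyloxy)-2-[4-(benzyloxy)phenyl]chroman-4-yl}chroman-3,4-diol
Product: 25 (2R,3R,4R)-6-[(2S,4S)-7,8-dihydroxy-2-(4-hydroxyphenyl)chroman-4-yl]-2-(4-hydroxyphenyl)chroman-3,4,7,8-tetrol
Conditions: H2 (1 atm), Pd(OH)2/C, EtOAc/MeOH, rt, neutral
Reagents that add atoms: none
Why: Hydrogenolysis of the six aryl benzyl ethers under neutral conditions, where they should cleave much faster than the secondary benzylic C4'–OH and the cyclic benzylic ether bonds, as in debenzylations of flavan-3-ols and of 4-hydroxyphenyl carbinols.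

**Compound list**
1 | 1-(2,3,4-trihydroxyphenyl)ethanone (gallacetophenone) | CC(=O)c1ccc(O)c(O)c1O | starting material
2 | 1-[3,4-bis(benzyloxy)-2-hydroxyphenyl]ethanone | CC(=O)c1ccc(OCc2ccccc2)c(OCc2ccccc2)c1O | intermediate
3 | 1-[3,4-bis(benzyloxy)-5-bromo-2-hydroxyphenyl]ethanone | CC(=O)c1cc(Br)c(OCc2ccccc2)c(OCc2ccccc2)c1O | intermediate
4 | 1-[3,4-bis(benzyloxy)-5-bromo-2-(methoxymethoxy)phenyl]ethanone | CC(=O)c1cc(Br)c(OCc2ccccc2)c(OCc2ccccc2)c1OCOC | intermediate
5 | 4-(benzyloxy)benzaldehyde | O=Cc1ccc(OCc2ccccc2)cc1 | starting material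
6 | (E)-1-[3,4-bis(benzyloxy)-5-bromo-2-(methoxymethoxy)phenyl]-3-[4-(benzyloxy)phenyl]prop-2-en-1-one | O=C(/C=C/c1ccc(OCc2ccccc2)cc1)c1cc(Br)c(OCc2ccccc2)c(OCc2ccccc2)c1OCOC | intermediate
7 | [3,4-bis(benzyloxy)-5-bromo-2-(methoxymethoxy)phenyl]{(2R,3S)-3-[4-(benzyloxy)phenyl]oxiran-2-yl}methanone | O=C([C@@H]1O[C@H]1c1ccc(OCc2ccccc2)cc1)c1cc(Br)c(OCc2ccccc2)c(OCc2ccccc2)c1OCOC | intermediate
8 | [3,4-bis(benzyloxy)-5-bromo-2-hydroxyphenyl]{(2R,3S)-3-[4-(benzyloxy)phenyl]oxiran-2-yl}methanone (formed in the flask) | O=C([C@@H]1O[C@H]1c1ccc(OCc2ccccc2)cc1)c1cc(Br)c(OCc2ccccc2)c(OCc2ccccc2)c1O | intermediate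
9 | (2R,3R)-7,8-bis(benzyloxy)-2-[4-(benzyloxy)phenyl]-6-bromo-3-hydroxychroman-4-one (2,3-trans) | O=C1[C@H](O)[C@@H](c2ccc(OCc3ccccc3)cc2)Oc2c(OCc3ccccc3)c(OCc3ccccc3)c(Br)cc21 | intermediate
10 | (2R,3S)-7,8-bis(benzyloxy)-2-[4-(benzyloxy)phenyl]-6-bromo-4-oxochroman-3-yl 4-nitrobenzoate (2,3-cis) | O=C1[C@@H](OC(=O)c2ccc([N+](=O)[O-])cc2)[C@@H](c2ccc(OCc3ccccc3)cc2)Oc2c(OCc3ccccc3)c(OCc3ccccc3)c(Br)cc21 | intermediate
11 | (2R,3R,4R)-7,8-bis(benzyloxy)-2-[4-(benzyloxy)phenyl]-6-bromo-4-hydroxychroman-3-yl 4-nitrobenzoate (all-cis, formed in the flask) | O[C@H]1[C@@H](OC(=O)c2ccc([N+](=O)[O-])cc2)[C@@H](c2ccc(OCc3ccccc3)cc2)Oc2c(OCc3ccccc3)c(OCc3ccccc3)c(Br)cc21 | intermediate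
12 | (2R,3R,4R)-7,8-bis(benzyloxy)-2-[4-(benzyloxy)phenyl]-6-bromochroman-3,4-diol (2,3-cis-3,4-cis) | O[C@H]1[C@@H](O)[C@@H](c2ccc(OCc3ccccc3)cc2)Oc2c(OCc3ccccc3)c(OCc3ccccc3)c(Br)cc21 | intermediate
13 | (2R,3S,4R)-7,8-bis(benzyloxy)-2-[4-(benzyloxy)phenyl]-6-bromo-3,4-bis[(tert-butyldimethylsilyl)oxy]chromane (all-cis) | CC(C)(C)[Si](C)(C)O[C@H]1[C@@H](O[Si](C)(C)C(C)(C)C)[C@@H](c2ccc(OCc3ccccc3)cc2)Oc2c(OCc3ccccc3)c(OCc3ccccc3)c(Br)cc21 | intermediate
14 | {(2R,3S,4R)-7,8-bis(benzyloxy)-2-[4-(benzyloxy)phenyl]-3,4-bis[(tert-butyldimethylsilyl)oxy]chroman-6-yl}boronic acid | CC(C)(C)[Si](C)(C)O[C@H]1[C@@H](O[Si](C)(C)C(C)(C)C)[C@@H](c2ccc(OCc3ccccc3)cc2)Oc2c(OCc3ccccc3)c(OCc3ccccc3)c(B(O)O)cc21 | intermediate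
15 | 2,3,4-trihydroxybenzaldehyde | O=Cc1ccc(O)c(O)c1O | starting material
16 | 3,4-bis(benzyloxy)-2-hydroxybenzaldehyde | O=Cc1ccc(OCc2ccccc2)c(OCc2ccccc2)c1O | intermediate
17 | 1-[4-(benzyloxy)phenyl]ethanone | CC(=O)c1ccc(OCc2ccccc2)cc1 | starting material
18 | (E)-3-[3,4-bis(benzyloxy)-2-hydroxyphenyl]-1-[4-(benzyloxy)phenyl]prop-2-en-1-one | O=C(/C=C/c1ccc(OCc2ccccc2)c(OCc2ccccc2)c1O)c1ccc(OCc2ccccc2)cc1 | intermediate
19 | (E)-3-{3,4-bis(benzyloxy)-2-[(tert-butyldimethylsilyl)oxy]phenyl}-1-[4-(benzyloxy)phenyl]prop-2-en-1-one | O=C(/C=C/c1ccc(OCc2ccccc2)c(OCc2ccccc2)c1O[Si](C)(C)C(C)(C)C)c1ccc(OCc2ccccc2)cc1 | intermediate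
20 | (3S)-1-[4-(benzyloxy)phenyl]-3-{3,4-bis(benzyloxy)-2-[(tert-butyldimethylsilyl)oxy]phenyl}-3-{(2R,3S,4R)-7,8-bis(benzyloxy)-2-[4-(benzyloxy)phenyl]-3,4-bis[(tert-butyldimethylsilyl)oxy]chroman-6-yl}propan-1-one | O=C(c1ccc(OCc2ccccc2)cc1)C[C@@H](c1cc2c(c(OCc3ccccc3)c1OCc1ccccc1)O[C@H](c1ccc(OCc3ccccc3)cc1)[C@H](O[Si](C)(C)C(C)(C)C)[C@@H]2O[Si](C)(C)C(C)(C)C)c1ccc(OCc2ccccc2)c(OCc2ccccc2)c1O[Si](C)(C)C(C)(C)C | intermediate
21 | (1R,3S)-1-[4-(benzyloxy)phenyl]-3-{3,4-bis(benzyloxy)-2-[(tert-butyldimethylsilyl)oxy]phenyl}-3-{(2R,3S,4R)-7,8-bis(benzyloxy)-2-[4-(benzyloxy)phenyl]-3,4-bis[(tert-butyldimethylsilyl)oxy]chroman-6-yl}propan-1-ol | O[C@@H](c1ccc(OCc2ccccc2)cc1)C[C@@H](c1cc2c(c(OCc3ccccc3)c1OCc1ccccc1)O[C@H](c1ccc(OCc3ccccc3)cc1)[C@H](O[Si](C)(C)C(C)(C)C)[C@@H]2O[Si](C)(C)C(C)(C)C)c1ccc(OCc2ccccc2)c(OCc2ccccc2)c1O[Si](C)(C)C(C)(C)C | intermediate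
22 | (1R,3R)-1-[4-(benzyloxy)phenyl]-3-[3,4-bis(benzyloxy)-2-hydroxyphenyl]-3-{(2R,3S,4R)-7,8-bis(benzyloxy)-2-[4-(benzyloxy)phenyl]-3,4-bis[(tert-butyldimethylsilyl)oxy]chroman-6-yl}propan-1-ol | O[C@@H](c1ccc(OCc2ccccc2)cc1)C[C@@H](c1cc2c(c(OCc3ccccc3)c1OCc1ccccc1)O[C@H](c1ccc(OCc3ccccc3)cc1)[C@H](O[Si](C)(C)C(C)(C)C)[C@@H]2O[Si](C)(C)C(C)(C)C)c1ccc(OCc2ccccc2)c(OCc2ccccc2)c1O | intermediate
23 | (2R,3S,4R)-7,8-bis(benzyloxy)-2-[4-(benzyloxy)phenyl]-6-{(2S,4R)-7,8-bis(benzyloxy)-2-[4-(benzyloxy)phenyl]chroman-4-yl}-3,4-bis[(tert-butyldimethylsilyl)oxy]chromane | O(Cc1ccccc1)c1ccc([C@@H]2C[C@@H](c3cc4c(c(OCc5ccccc5)c3OCc3ccccc3)O[C@H](c3ccc(OCc5ccccc5)cc3)[C@H](O[Si](C)(C)C(C)(C)C)[C@@H]4O[Si](C)(C)C(C)(C)C)c3ccc(OCc4ccccc4)c(OCc4ccccc4)c3O2)cc1 | intermediate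
24 | (2R,3R,4R)-7,8-bis(benzyloxy)-2-[4-(benzyloxy)phenyl]-6-{(2S,4R)-7,8-bis(benzyloxy)-2-[4-(benzyloxy)phenyl]chroman-4-yl}chroman-3,4-diol | O(Cc1ccccc1)c1ccc([C@@H]2C[C@@H](c3cc4c(c(OCc5ccccc5)c3OCc3ccccc3)O[C@H](c3ccc(OCc5ccccc5)cc3)[C@H](O)[C@@H]4O)c3ccc(OCc4ccccc4)c(OCc4ccccc4)c3O2)cc1 | intermediate
25 | (2R,3R,4R)-6-[(2S,4S)-7,8-dihydroxy-2-(4-hydroxyphenyl)chroman-4-yl]-2-(4-hydroxyphenyl)chroman-3,4,7,8-tetrol | Oc1ccc([C@@H]2C[C@@H](c3cc4c(c(O)c3O)O[C@H](c3ccc(O)cc3)[C@H](O)[C@@H]4O)c3ccc(O)c(O)c3O2)cc1 | target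

**Step count and risks**
Total: 19 steps. Longest linear sequence: 16 steps (steps 1–10, then 14–19).

Steps most likely to fail:

Step 17. Ionisation of the 4-benzyloxybenzylic oxyphosphonium ion (SN1 leakage) would erode the configuration at C2, and elimination to the styrene could compete. The fallback sets out from ketone 20 and returns at 23. KHF2 in MeOH would free the keto phenol F1. Warming F1 with PPTS in toluene over molecular sieves should cyclodehydrate it through its hemiketal to the 2,4-diaryl-4H-chromene F2, the O1–C2 bond then being present as an enol ether. Asymmetric hydrogenation of the enol-ether double bond with [Ir(cod)(L)]B[3,5-(CF3)2C6H3]4 (L = a chiral phosphine–oxazoline) under H2 would give 23. The ligand enantiomer has to be the one that adds hydrogen to the face syn to the C4 aryl group, so the catalyst must override the substrate's preference for the 2,4-cis isomer.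

Step 14. Slow insertion at an enone β-carbon flanked by an ortho-silyloxy aryl group, protodeboronation of the electron-rich boronic acid, and mismatched double stereodifferentiation could each stall the addition or lower its selectivity. The fallback sets out from bromide 13 and enone 19 and returns at 20. Bromine–lithium exchange on 13 (n-BuLi, THF, −78 °C), transmetallation with MgBr2·OEt2 and conjugate addition mediated by CuBr·SMe2 should give 20 together with its methine epimer F3. The two are diastereomers because of the lower-unit stereocentres and would be separated by chromatography.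

Step 7. Enolisation at C3', reversible opening of ring F, or loss of the activated oxygen to give the flavone could compete with displacement. The fallback sets out from 9 and returns at 12. Tf2O and pyridine in CH2Cl2 at −20 °C would give the 3-O-triflate F4. Lattrell–Dax displacement with KNO2 and 18-crown-6 in DMF, with hydrolysis of the nitrite ester on work-up, should give the 2,3-cis-dihydroflavonol F5. NaBH4 reduction as in step 8 would then give 12.

**Further compounds**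
F1 | step 17 | (3R)-1-[4-(benzyloxy)phenyl]-3-[3,4-bis(benzyloxy)-2-hydroxyphenyl]-3-{(2R,3S,4R)-7,8-bis(benzyloxy)-2-[4-(benzyloxy)phenyl]-3,4-bis[(tert-butyldimethylsilyl)oxy]chroman-6-yl}propan-1-one | O=C(c1ccc(OCc2ccccc2)cc1)C[C@@H](c1cc2c(c(OCc3ccccc3)c1OCc1ccccc1)O[C@H](c1ccc(OCc3ccccc3)cc1)[C@H](O[Si](C)(C)C(C)(C)C)[C@@H]2O[Si](C)(C)C(C)(C)C)c1ccc(OCc2ccccc2)c(OCc2ccccc2)c1O
F2 | step 17 | 7,8-bis(benzyloxy)-2-[4-(benzyloxy)phenyl]-4-{(2R,3S,4R)-7,8-bis(benzyloxy)-2-[4-(benzyloxy)phenyl]-3,4-bis[(tert-butyldimethylsilyl)oxy]chroman-6-yl}-4H-chromene (C4 as in 23) | O(Cc1ccccc1)c1ccc(C2=C[C@@H](c3cc4c(c(OCc5ccccc5)c3OCc3ccccc3)O[C@H](c3ccc(OCc5ccccc5)cc3)[C@H](O[Si](C)(C)C(C)(C)C)[C@@H]4O[Si](C)(C)C(C)(C)C)c3ccc(OCc4ccccc4)c(OCc4ccccc4)c3O2)cc1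
F3 | step 14 | (3R)-methine epimer of 20 | O=C(c1ccc(OCc2ccccc2)cc1)C[C@H](c1cc2c(c(OCc3ccccc3)c1OCc1ccccc1)O[C@H](c1ccc(OCc3ccccc3)cc1)[C@H](O[Si](C)(C)C(C)(C)C)[C@@H]2O[Si](C)(C)C(C)(C)C)c1ccc(OCc2ccccc2)c(OCc2ccccc2)c1O[Si](C)(C)C(C)(C)C
F4 | step 7 | (2R,3R)-7,8-bis(benzyloxy)-2-[4-(benzyloxy)phenyl]-6-bromo-4-oxochroman-3-yl trifluoromethanesulfonate | O=C1[C@H](OS(=O)(=O)C(F)(F)F)[C@@H](c2ccc(OCc3ccccc3)cc2)Oc2c(OCc3ccccc3)c(OCc3ccccc3)c(Br)cc21
F5 | step 7 | (2R,3S)-7,8-bis(benzyloxy)-2-[4-(benzyloxy)phenyl]-6-bromo-3-hydroxychroman-4-one (2,3-cis) | O=C1[C@@H](O)[C@@H](c2ccc(OCc3ccccc3)cc2)Oc2c(OCc3ccccc3)c(OCc3ccccc3)c(Br)cc21
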